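## The problem

The target is an achiral flavonol: a 4H-chromen-4-one whose pyranone ring C is fused to ring A along C4a–C8a and carries the 4-methoxyphenyl ring B at C2. It has no stereocentre, so nothing has to be controlled in space; every difficulty lies in regiochemistry and in telling the oxygen atoms apart. Ring A is hexasubstituted (C5 to C8 all carry oxygen, no C–H remains); the C5 oxygen must end as a free phenol, three others stay methylated, and C3 on ring C needs a second free hydroxyl. The classical flavonol synthesis, alkaline peroxide oxidation of a 2'-hydroxychalcone (Algar–Flynn–Oyamada), is known to divert to aurones when the 6'-position carries a methoxyl, which is the pattern here, so the C3 oxygen must arrive another way. The electron-rich ring A and the finished 3,5-dihydroxy-4-keto array are easily oxidised and chelate strongly, so both hydroxyls are best revealed last, and hot alkali or strong oxidants avoided once ring C exists. The enabling feature is that C4 is bonded to C4a, whose two neighbours C5 and C8a both carry oxygen on a ring without hydrogen. An open-chain ketone with C4a on a pentamethoxyphenyl ring is therefore symmetric about the C4–C4a axis: either ortho methoxy oxygen can become O1 and the other is automatically the C5 methoxyl, so ring C closes without a regiochemical question. The same geometry later singles out the C5 methyl ether, the only one peri to the C4 carbonyl, for chelation-controlled cleavage.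

## Retrosynthesis

**18 to 17.** The last cut is the O–CH3 bond at C5, leading back to the pentamethyl flavonol 17. Only this ether lies peri to the C4 carbonyl, so a Lewis acid can pick it out. The neighbouring option, a different protecting group on the C5 oxygen, would destroy the symmetry that ring closure relies on and would add steps. Precursor 17 is simpler because all ring A oxygens are alike. The forward step must cleave one methyl ether of five in the presence of the free 3-hydroxyl.

**17 to 14.** The C3–O bond is traced back to a C3–I bond in the 3-iodoflavone 14. Oxidising a chalcone at this carbon is the aurone-prone reaction named above, and oxidising a finished flavone needs a strong base or a dioxirane. An iodide, by contrast, is what an electrophile-triggered closure of ring C leaves at C3 at no extra cost. The forward step must turn an alkenyl iodide next to a ketone into a hydroxyl without opening the pyranone; iodine–magnesium exchange, borate formation and peroxide oxidation do this through the magnesium species 15 and the borate 16.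

**14 to 12 (key disconnection).** The O1–C2 and C3–I bonds are cut together, opening ring C to the ynone 12. A cut at O1–C8a would need a leaving group on a hexasubstituted arene, and a cut at C4–C4a would need a Friedel–Crafts closure that delivers the wrong oxidation level. The chosen cut removes a ring and the halogen in one operation, and the precursor is acyclic and symmetric. The forward reaction must close 6-endo and not 5-exo, and must shed a methyl group from the oxonium ion 13.

**12 to 5 and 9.** The C4–C4a bond between the carbonyl and ring A is cut, giving pentamethoxybenzene 5 and the alkynyl Weinreb amide 9. Arene 5 has a single C–H flanked by two methoxyls, so its lithiation to 10 is unambiguous. Amide 9 brings the three-carbon unit at the ketone oxidation level. Cutting the carbonyl–alkyne bond instead (aldehyde plus acetylide, then oxidation) would cost two more steps. The forward step needs a clean single addition of a hindered aryllithium, through the chelated adduct 11.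

**9 to 6 and 7.** The bond between the alkyne carbon and the amide carbonyl is cut, giving 4-ethynylanisole 6 and the carbamoyl chloride 7, both purchasable. The forward step is acylation of the lithium acetylide 8.

**5 to 4 to 1.** One O–CH3 bond of 5 is cut to give phenol 4. The C–O bond of 4 is then cut to give 1,2,3,4-tetramethoxybenzene 1, whose two C–H positions are equivalent. Lithiation to 2, borylation to 3 and oxidation install the fifth oxygen in one flask, where formylation followed by Dakin oxidation would take two.

## Roads not taken

**Alternative 1:** Here O1–C8a and C4–C4a are cut together. Fluoride (CsF) would release 3,4,5,6-tetramethoxybenzyne A2 from the silyl triflate A4. The aryne would take up the carboxylate oxygen of (Z)-2-(benzyloxy)-3-(4-methoxyphenyl)prop-2-enoic acid A3 at one carbon and, after acyl transfer through a four-membered intermediate, the acyl group at the other, giving the 2'-hydroxychalcone-type ketone A1.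
- Merits: two ring A bonds form at once, the symmetric aryne poses no regiochemical question, and the C3 oxygen is present from the start. In that last respect this road is better than the chosen one, which needs a separate iodine-to-oxygen exchange.
- Weak points: A4 is a hexasubstituted arene that needs about four steps from phenol 4 (bromination, silylation, retro-Brook shift, triflation), and A3 needs its own synthesis. The aryl anion formed after oxygen attack can be protonated or can add to the enoate in conjugate fashion. The step closes no ring, so A1 must still be cyclised, oxidised to the flavone level and debenzylated before the C5 ether is cleaved.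
- Comparison: the chosen plan closes ring C in its key step, needs no protecting group and is shorter overall.

**Alternative 2:** Here the C4–C4a bond is cut. The 3-aryloxy-2-hydroxy acid A6 would be activated by trifluoroacetic anhydride as a mixed anhydride and would acylate the only free carbon of its tetramethoxyphenoxy ring, closing ring C as the trans-3-hydroxyflavanone A5 (racemic).
- Merits: the site of acylation is fixed because ring A has one C–H, and the C3 oxygen is again in place from the start, an advantage over the chosen plan.
- Weak points: A6 contains a benzylic aryl ether activated by a 4-methoxyphenyl group, which can ionise under the acidic acylating conditions and lose the phenol. Two stereocentres are made only to be destroyed. A5 is one oxidation level too low, so a dehydrogenation to 17 must follow, on an electron-rich substrate prone to ring contraction or over-oxidation.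
- Comparison: the chosen plan forms ring C directly at the flavone oxidation level from a robust ynone, and pays for that with the iodide exchange.

**Alternative 3:** Here ring A is not bought but grown. A C5-metalated pyranone would add to dimethyl squarate A9 to give the 4-hydroxycyclobutenone A8. On heating in xylene A8 would open to a dienylketene, whose ketene carbon bonds to the pyranone C–H carbon (Moore-type ring expansion), forming C8–C8a and ring A as the 5,8-hydroquinone A7.
- Merits: no pentaoxygenated benzene is needed, and the C5 hydroxyl emerges free, so no final demethylation is required. This is a real advantage over the chosen plan.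
- Weak points: the 3-benzyloxy-2-arylpyranone and its regioselective metalation are a multistep problem of their own. Electrocyclisation onto a pyranone enol-ether carbon is less secure than onto a benzene ring. A7 is an air-sensitive hydroquinone that oxidises readily to the 5,8-quinone. The C8 hydroxyl must be methylated without touching C5, and the benzyl group removed.
- Comparison: the chosen plan answers with a shorter sequence on stable intermediates and with a known cleavage of the peri ether.

Key step: step 5

Assumption: compounds 1, 6 and 7 are taken as purchasable; the target has no stereocentre, so no configuration has to be set.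

## Route

Step 1
Reactants: 1 1,2,3,4-tetramethoxybenzene
Product: 4 2,3,4,5-tetramethoxyphenol, via aryllithium 2 (not isolated), via lithium aryltrimethoxyborate 3 (not isolated)
Conditions: n-BuLi, TMEDA, THF, 0 °C; B(OMe)3, −78 °C to rt; AcOH, 30% aq H2O2, 0 °C to rt
Reagents that add atoms: hydrogen peroxide, OO
Why: Directed ortho-lithiation of 1 can only occur at one of its two equivalent C–H positions, each next to a methoxyl; aryllithium 2 is trapped as borate 3, and peroxide oxidation with aryl migration from boron to oxygen (the standard oxidation of arylboron compounds to phenols) should give 4 in one flask.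

Step 2
Reactants: 4 2,3,4,5-tetramethoxyphenol
Product: 5 pentamethoxybenzene
Conditions: MeI, K2CO3, DMF, rt
Reagents that add atoms: iodomethane, CI
Why: Williamson O-methylation of the only free hydroxyl; it is run under inert gas on freshly prepared 4 because the electron-rich phenoxide is sensitive to air.

Step 3
Reactants: 6 4-ethynylanisole; 7 N-methoxy-N-methylcarbamoyl chloride
Product: 9 N-methoxy-3-(4-methoxyphenyl)-N-methylprop-2-ynamide, via lithium acetylide 8 (not isolated)
Conditions: n-BuLi, THF, −78 °C; then 7, −78 to 0 °C
Reagents that add atoms: none
Why: Deprotonation of the terminal alkyne and acylation of acetylide 8 by the carbamoyl chloride is the standard preparation of alkynyl Weinreb amides; the amide formed does not react further with the acetylide at low temperature.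

Step 4
Reactants: 5 pentamethoxybenzene; 9 N-methoxy-3-(4-methoxyphenyl)-N-methylprop-2-ynamide
Product: 12 3-(4-methoxyphenyl)-1-(2,3,4,5,6-pentamethoxyphenyl)prop-2-yn-1-one, via pentamethoxyphenyllithium 10 (not isolated), via lithium hemiaminal alkoxide 11 (not isolated)
Conditions: n-BuLi, THF, 0 °C; then 9, −78 to −40 °C; inverse quench into cold 1 M HCl
Reagents that add atoms: none
Why: Weinreb ketone synthesis: the single C–H of 5 lies between two methoxyls and is lithiated cleanly, and 10 adds once to the unhindered alkynyl amide carbonyl to give the chelated adduct 11, which holds until the quench; the cold acid protonates the released N,O-dimethylhydroxylamine and so keeps it from adding to the ynone.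

Step 5
Reactants: 12 3-(4-methoxyphenyl)-1-(2,3,4,5,6-pentamethoxyphenyl)prop-2-yn-1-one
Product: 14 3-iodo-5,6,7,8-tetramethoxy-2-(4-methoxyphenyl)-4H-chromen-4-one, via O-methyloxonium chloride 13 (not isolated)
Conditions: ICl (1.2 equiv), CH2Cl2, −78 °C; aq Na2S2O3
Reagents that add atoms: iodine monochloride, ClI
Why: ICl, a polarised source of electrophilic iodine, activates the alkyne of 12 as an iodonium ion whose positive charge sits on the carbon bonded to the 4-methoxyphenyl group, which is also the electrophilic β-carbon of the ynone. One of the two equivalent ortho methoxy oxygens adds anti to iodine at that carbon, forming O1–C2 and C3–I and closing ring C in the 6-endo-dig mode to give oxonium chloride 13. Chloride then removes the methyl group from the oxonium oxygen by SN2 displacement (MeCl is lost), which makes the closure irreversible and leaves the neutral 3-iodoflavone 14. The closest known reaction type is the ICl-induced cyclisation of 2-methoxyaryl alkynyl ketones to 3-iodochromones and 3-iodoflavones, which tolerates methoxylated aryl groups on the alkyne. No stereocentre is formed. The step needs 6-endo over 5-exo closure (attack at the carbon next to the carbonyl would give a benzofuranone), and the cation-stabilising anisyl group and the ynone polarisation both direct oxygen to the distal carbon. It needs no choice between the two ortho oxygens, because the pentamethoxyphenyl ring is symmetric. It also needs the alkyne to outcompete the arenes for iodine, which is secured by a ring A without C–H, a ring B deactivated by conjugation with the ynone, low temperature and only a slight excess of ICl.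

Step 6
Reactants: 14 3-iodo-5,6,7,8-tetramethoxy-2-(4-methoxyphenyl)-4H-chromen-4-one
Product: 17 3-hydroxy-5,6,7,8-tetramethoxy-2-(4-methoxyphenyl)-4H-chromen-4-one, via 3-magnesioflavone 15 (not isolated), via magnesium flavonylborate 16 (not isolated)
Conditions: iPrMgCl·LiCl, THF, −40 °C; B(OMe)3, −40 to 0 °C; AcOH, 30% aq H2O2, 0 °C to rt
Reagents that add atoms: hydrogen peroxide, OO
Why: Iodine–magnesium exchange at the electron-poor alkenyl iodide should be faster than addition to the vinylogous-ester carbonyl, which the peri methoxyl also shields; 15 is trapped cold as borate 16 and oxidised with carbon-to-oxygen migration, the metalation–borylation–oxidation sequence by which 3-metalated flavones are converted into flavonols.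

Step 7
Reactants: 17 3-hydroxy-5,6,7,8-tetramethoxy-2-(4-methoxyphenyl)-4H-chromen-4-one
Product: 18 3,5-dihydroxy-6,7,8-trimethoxy-2-(4-methoxyphenyl)-4H-chromen-4-one
Conditions: BCl3 (3 equiv), CH2Cl2, −78 to 0 °C; aq HCl, MeOH
Reagents that add atoms: none
Why: Chelation-controlled ether cleavage: boron held between the C4 carbonyl oxygen and the peri C5 methoxy oxygen forms a six-membered chelate and chloride removes that methyl as MeCl, while the ethers at C6, C7, C8 and C4' lack this assistance at low temperature; one equivalent of BCl3 is consumed by the 3-hydroxyl, hence the excess.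

## Compound list

1 | 1,2,3,4-tetramethoxybenzene | COc1ccc(OC)c(OC)c1OC | starting material
2 | (2,3,4,5-tetramethoxyphenyl)lithium | [Li]c1cc(OC)c(OC)c(OC)c1OC | intermediate (not isolated)
3 | lithium trimethoxy(2,3,4,5-tetramethoxyphenyl)borate | [Li+].CO[B-](OC)(OC)c1cc(OC)c(OC)c(OC)c1OC | intermediate (not isolated)
4 | 2,3,4,5-tetramethoxyphenol | Oc1cc(OC)c(OC)c(OC)c1OC | intermediate
5 | pentamethoxybenzene | COc1cc(OC)c(OC)c(OC)c1OC | intermediate
6 | 4-ethynylanisole (1-ethynyl-4-methoxybenzene) | C#Cc1ccc(OC)cc1 | starting material
7 | N-methoxy-N-methylcarbamoyl chloride | CON(C)C(Cl)=O | starting material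
8 | lithium (4-methoxyphenyl)acetylide | [Li]C#Cc1ccc(OC)cc1 | intermediate (not isolated)
9 | N-methoxy-3-(4-methoxyphenyl)-N-methylprop-2-ynamide | CON(C)C(=O)C#Cc1ccc(OC)cc1 | intermediate
10 | (pentamethoxyphenyl)lithium | [Li]c1c(OC)c(OC)c(OC)c(OC)c1OC | intermediate (not isolated)
11 | lithium 1-[methoxy(methyl)amino]-3-(4-methoxyphenyl)-1-(pentamethoxyphenyl)prop-2-yn-1-olate (racemic) | COc1ccc(C#CC(O[Li])(N(C)OC)c2c(OC)c(OC)c(OC)c(OC)c2OC)cc1 | intermediate (not isolated)
12 | 3-(4-methoxyphenyl)-1-(2,3,4,5,6-pentamethoxyphenyl)prop-2-yn-1-one | COc1ccc(C#CC(=O)c2c(OC)c(OC)c(OC)c(OC)c2OC)cc1 | intermediate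
13 | 3-iodo-5,6,7,8-tetramethoxy-2-(4-methoxyphenyl)-1-methyl-4-oxo-4H-chromen-1-ium chloride | COc1ccc(C2=C(I)C(=O)c3c(OC)c(OC)c(OC)c(OC)c3[O+]2C)cc1.[Cl-] | intermediate (not isolated)
14 | 3-iodo-5,6,7,8-tetramethoxy-2-(4-methoxyphenyl)-4H-chromen-4-one | COc1ccc(-c2oc3c(OC)c(OC)c(OC)c(OC)c3c(=O)c2I)cc1 | intermediate
15 | chloro[5,6,7,8-tetramethoxy-2-(4-methoxyphenyl)-4-oxo-4H-chromen-3-yl]magnesium | COc1ccc(-c2oc3c(OC)c(OC)c(OC)c(OC)c3c(=O)c2[Mg]Cl)cc1 | intermediate (not isolated)
16 | chloromagnesium trimethoxy[5,6,7,8-tetramethoxy-2-(4-methoxyphenyl)-4-oxo-4H-chromen-3-yl]borate | COc1ccc(-c2oc3c(OC)c(OC)c(OC)c(OC)c3c(=O)c2[B-](OC)(OC)OC)cc1.[Mg+2].[Cl-] | intermediate (not isolated)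
17 | 3-hydroxy-5,6,7,8-tetramethoxy-2-(4-methoxyphenyl)-4H-chromen-4-one | COc1ccc(-c2oc3c(OC)c(OC)c(OC)c(OC)c3c(=O)c2O)cc1 | intermediate
18 | 3,5-dihydroxy-6,7,8-trimethoxy-2-(4-methoxyphenyl)-4H-chromen-4-one (3,5-dihydroxy-6,7,8,4'-tetramethoxyflavone) | COc1ccc(-c2oc3c(OC)c(OC)c(OC)c(O)c3c(=O)c2O)cc1 | target

## Step count and risk

Total steps: 7. Longest linear sequence: 6 (steps 1, 2, 4, 5, 6, 7); step 3 is a one-step side branch.

**Step 5 (key step).** The most likely failure is attack of ICl on the electron-rich arenes instead of productive closure: oxidative demethylation of ring A towards a quinone, or iodination of ring B next to its methoxyl. Plain addition of I–Cl across the alkyne is also possible, because the di-ortho-substituted ketone is twisted out of the ring A plane and must flatten as ring C forms. The fallback gives up the alkyne; it sets out from phenol 4 and rejoins the route at flavonol 17. Acylation of 4 at its only free position with AcOH and BF3·OEt2 (Fries-type ortho-acylation) would give 1-(2-hydroxy-3,4,5,6-tetramethoxyphenyl)ethan-1-one F1. Claisen–Schmidt condensation with 4-methoxybenzaldehyde (KOH, EtOH) would give the chalcone (E)-1-(2-hydroxy-3,4,5,6-tetramethoxyphenyl)-3-(4-methoxyphenyl)prop-2-en-1-one F2. Oxidative cyclisation with catalytic I2 in DMSO at 130 °C would give 5,6,7,8-tetramethoxy-2-(4-methoxyphenyl)-4H-chromen-4-one F3. Lithiation of F3 at C3 with LDA at −78 °C, trapping with B(OMe)3 and oxidation with H2O2/AcOH would then install the hydroxyl and deliver 17, avoiding the aurone-prone peroxide oxidation of the chalcone.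

**Step 6.** The 3-magnesio species 15 carries the ring oxygen anti on the neighbouring carbon, so β-elimination with ring opening to an alkynyl ketone phenoxide is the main danger; addition of the Grignard reagent to C4 or C2 before exchange is the second. The fallback sets out from 14 and returns at 17 without any polar organometallic. Miyaura borylation (B2pin2, PdCl2(dppf), KOAc, dioxane, 80 °C) would give 5,6,7,8-tetramethoxy-2-(4-methoxyphenyl)-3-(4,4,5,5-tetramethyl-1,3,2-dioxaborolan-2-yl)-4H-chromen-4-one F4, and oxidation with NaBO3·4H2O in THF/H2O would give 17.

**Step 4.** Two things may go wrong. The hindered aryllithium 10 may add sluggishly, or may act as a base and fragment the N-methoxy group of 9 with loss of formaldehyde; or conjugate addition of the released amine to the ynone may occur during work-up. The fallback sets out from 5 and returns at 12. Lithiation as before and quench with DMF would give 2,3,4,5,6-pentamethoxybenzaldehyde F5. Addition of lithium acetylide 8 (from 6 and n-BuLi) would give racemic 3-(4-methoxyphenyl)-1-(2,3,4,5,6-pentamethoxyphenyl)prop-2-yn-1-ol F6, and MnO2 in CH2Cl2 would oxidise it to 12.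

**Step 7.** The 3-O-boron chelate may occupy the carbonyl and slow the cleavage, and forcing the reaction risks a second demethylation at C6 through the new C5 boron phenoxide. The fallback reverses the order of the last two steps; it sets out from 14 and returns at 18. BCl3 in CH2Cl2 at −78 to 0 °C on the iodide, where no 3-hydroxyl interferes, would give 5-hydroxy-3-iodo-6,7,8-trimethoxy-2-(4-methoxyphenyl)-4H-chromen-4-one F7. Exchange with iPrMgCl·LiCl (2.2 equiv, the first deprotonating the phenol), B(OMe)3 and H2O2/AcOH would then give 18 directly.

**Step 1.** Incomplete lithiation, or over-oxidation of the very electron-rich phenol during the peroxide stage, would erode material at the start. The fallback sets out from 1 and returns at 4. Rieche formylation (Cl2CHOMe, TiCl4, CH2Cl2, 0 °C) would give 2,3,4,5-tetramethoxybenzaldehyde F8. Dakin-type Baeyer–Villiger oxidation with mCPBA in CH2Cl2 would give 2,3,4,5-tetramethoxyphenyl formate F9, and hydrolysis with aqueous KOH would release 4.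

## Further compounds

F1 | step 5 | 1-(2-hydroxy-3,4,5,6-tetramethoxyphenyl)ethan-1-one | CC(=O)c1c(O)c(OC)c(OC)c(OC)c1OC
F2 | step 5 | (E)-1-(2-hydroxy-3,4,5,6-tetramethoxyphenyl)-3-(4-methoxyphenyl)prop-2-en-1-one | COc1ccc(/C=C/C(=O)c2c(O)c(OC)c(OC)c(OC)c2OC)cc1
F3 | step 5 | 5,6,7,8-tetramethoxy-2-(4-methoxyphenyl)-4H-chromen-4-one | COc1ccc(-c2cc(=O)c3c(OC)c(OC)c(OC)c(OC)c3o2)cc1
F4 | step 6 | 5,6,7,8-tetramethoxy-2-(4-methoxyphenyl)-3-(4,4,5,5-tetramethyl-1,3,2-dioxaborolan-2-yl)-4H-chromen-4-one | COc1ccc(-c2oc3c(OC)c(OC)c(OC)c(OC)c3c(=O)c2B4OC(C)(C)C(C)(C)O4)cc1
F5 | step 4 | 2,3,4,5,6-pentamethoxybenzaldehyde | O=Cc1c(OC)c(OC)c(OC)c(OC)c1OC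
F6 | step 4 | 3-(4-methoxyphenyl)-1-(2,3,4,5,6-pentamethoxyphenyl)prop-2-yn-1-ol (racemic) | COc1ccc(C#CC(O)c2c(OC)c(OC)c(OC)c(OC)c2OC)cc1
F7 | step 7 | 5-hydroxy-3-iodo-6,7,8-trimethoxy-2-(4-methoxyphenyl)-4H-chromen-4-one | COc1ccc(-c2oc3c(OC)c(OC)c(OC)c(O)c3c(=O)c2I)cc1
F8 | step 1 | 2,3,4,5-tetramethoxybenzaldehyde | O=Cc1cc(OC)c(OC)c(OC)c1OC
F9 | step 1 | 2,3,4,5-tetramethoxyphenyl formate | O=COc1cc(OC)c(OC)c(OC)c1OC
A1 | alternative 1 | (Z)-2-(benzyloxy)-1-(2-hydroxy-3,4,5,6-tetramethoxyphenyl)-3-(4-methoxyphenyl)prop-2-en-1-one | COc1ccc(/C=C(\OCc2ccccc2)C(=O)c2c(O)c(OC)c(OC)c(OC)c2OC)cc1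
A2 | alternative 1 | 3,4,5,6-tetramethoxybenzyne | COC1=C(OC)C(OC)=C(OC)C#C1
A3 | alternative 1 | (Z)-2-(benzyloxy)-3-(4-methoxyphenyl)prop-2-enoic acid | COc1ccc(/C=C(\OCc2ccccc2)C(=O)O)cc1
A4 | alternative 1 | 2,3,4,5-tetramethoxy-6-(trimethylsilyl)phenyl trifluoromethanesulfonate | COc1c(OC)c(OC)c(OS(=O)(=O)C(F)(F)F)c([Si](C)(C)C)c1OC
A5 | alternative 2 | trans-3-hydroxy-5,6,7,8-tetramethoxy-2-(4-methoxyphenyl)chroman-4-one (racemic, one enantiomer drawn) | COc1ccc([C@H]2Oc3c(OC)c(OC)c(OC)c(OC)c3C(=O)[C@@H]2O)cc1
A6 | alternative 2 | 2-hydroxy-3-(4-methoxyphenyl)-3-(2,3,4,5-tetramethoxyphenoxy)propanoic acid (racemic, relative configuration leading to the trans product, one enantiomer drawn) | COc1ccc([C@H]([C@@H](O)C(O)=O)Oc2cc(OC)c(OC)c(OC)c2OC)cc1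
A7 | alternative 3 | 3-(benzyloxy)-5,8-dihydroxy-6,7-dimethoxy-2-(4-methoxyphenyl)-4H-chromen-4-one | COc1ccc(-c2oc3c(O)c(OC)c(OC)c(O)c3c(=O)c2OCc2ccccc2)cc1
A8 | alternative 3 | 3-(benzyloxy)-5-(1-hydroxy-2,3-dimethoxy-4-oxocyclobut-2-en-1-yl)-2-(4-methoxyphenyl)-4H-pyran-4-one (racemic) | COc1ccc(-c2occ(C3(O)C(OC)=C(OC)C3=O)c(=O)c2OCc2ccccc2)cc1
A9 | alternative 3 | dimethyl squarate (3,4-dimethoxycyclobut-3-ene-1,2-dione) | COC1=C(OC)C(=O)C1=O
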